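A curve that starts slowly invites us to extrapolate it back and round its order to a whole number, so we compare flasks at the same late time instead.

| flask | L | G | time |
|---|---|---|---|
| ochre | 1.00 M | 0.800 M |  |
| grey | 0.400 M | 0.200 M |  |
| red | 1.00 M | 1.20 M |  |
| amber | 1.50 M | 0.800 M |  |
| green | 0.250 M | 0.200 M | 27 min |

| run | time / min | [J] / M |
|---|---|---|
| ochre run | 3.9 | 0.088 |
| ochre run | 7.7 | 0.214 |
| ochre run | 12 | 0.329 |
| ochre run | 15 | 0.375 |
| ochre run | 19 | 0.426 |
| ochre run | 23 | 0.460 |
| ochre run | 27 | 0.476 |
| grey run | 3.9 | 0.009 |
| grey run | 7.7 | 0.026 |
| grey run | 12 | 0.051 |
| grey run | 15 | 0.066 |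
| grey run | 19 | 0.079 |
| grey run | 23 | 0.092 |
| grey run | 27 | 0.086 |
| red run | 3.9 | 0.122 |
| red run | 7.7 | 0.281 |
| red run | 12 | 0.413 |
| red run | 15 | 0.482 |
| red run | 19 | 0.533 |
| red run | 23 | 0.560 |
| red run | 27 | 0.577 |
| amber run | 3.9 | 0.125 |
| amber run | 7.7 | 0.298 |
| amber run | 12 | 0.441 |
| amber run | 15 | 0.507 |
| amber run | 19 | 0.557 |
| amber run | 23 | 0.586 |
| amber run | 27 | 0.599 |

(standard deviation of a reading: 0.003 M)

- Overall: L + G -> J.
- Constant volume, constant temperature.
- "The second partner" is G.
- An order is taken over about fifteen percent of the charge, up and down.

- the exponent of [G] in the starting rate at the charge of the ochre run (at the point where two percent of the L have become J)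
- the exponent of [L] in the starting rate at the charge of the ochre run (at the point where two percent of the L have become J) (one fixed amount of J, the same in the runs compared)
- J in the green run at 27 min, as a share of the L charged

At 27 min, amber read 0.599 M and ochre 0.476 M, with the same G charge and a ratio of L charges of 1.50. That gives 0.567, the charge exponent of L: the logarithm of the ratio of J at one time over the logarithm of the ratio of L charges, with the G charge held fixed. The same rule on red against ochre, with the L charge held fixed, gives 0.475 for G. Both are our reckonings, taken from ochre's charge upward, and we let them stand in for the exponents asked, although they are read at the end of the runs and not at the start.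

For green we start from grey, which has the same G charge. Grey's last two readings, 0.092 M at 23 min and 0.086 M at 27 min, fall by twice the scatter after a steady climb, so we read that fall as scatter and take the higher reading, 0.0920 M, as our estimate for grey at 27 min.

Two extremes can be solved at once. If J followed the L charge in proportion, green would repeat grey's share, 23.0%. If J ignored the L charge, green would repeat grey's amount, a share of 36.8%. The exponent lies between these cases , so green should lie between them too. Assuming that it holds down at grey's charge, we scale grey's amount by the ratio of L charges raised to that exponent, which gives a share of 28.2%.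

The forecast gave 0.9 for G, 0.9 for L and 25% for green, holding that early rates “point to orders near 1 in both L and G”. Its exponents stand higher than ours , and its share lower.

The flask gives 0.53 for G, 0.60 for L and 25.5% for green.

    L → X (0.1158 min⁻¹)
    X + G → J (0.1998 M⁻¹ min⁻¹)
    X → Z (0.03942 min⁻¹)
    J → Xi (0.006180 min⁻¹)
    L → Qa (0.01854 min⁻¹)

The step from L to Qa moves the readings by 8.7 times the scatter, root mean square. Carried to green, the charge exponent turns our estimate for grey, 0.0920 M, into 0.0705 M of J at 27 min, and the flask gives 0.0637 M.

The earlier runs and the new flask are calculated for an exercise; scatter was added.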